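**Retrosynthetic overview** (carotenoid locants; ring A = hydroxycyclohexene carrying the CH2–C(=O) arm, ring B = cyclohexene with the allylic hydroxyl)

1. The target (siphonein) is reached by removing two silyl ethers after a C11=C12 Wittig union of a C25 phosphonium salt (ring B half) with a C15 keto-enal ester (ring A half).
2. The C25 salt comes from (2E,4E,6E)-2,7-dimethylocta-2,4,6-trienedial and a C15 phosphonium salt made from (R)-α-ionone; ring B is bought, and its C3' hydroxyl is set by allylic oxidation and trans-selective hydride reduction.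
3. The 19-acyloxy-8-oxo-9-ene unit is a rearranged Morita–Baylis–Hillman ester: ring A vinyl ketone plus 2,2-dimethoxyacetaldehyde, SN2' bromination, then displacement by (E)-dodec-2-enoate.
4. Ring A, the only ring made (step 5), is closed at the C1–C6 bond: a tertiary C1 radical, made by hydrogen-atom transfer to an isopropenyl group, adds 6-endo to the central carbon of an acyclic 2,3-dienoate. The enabling feature is that the quaternary gem-dimethyl carbon C1 is bonded to C6 of a tetrasubstituted C5=C6 alkene that is skipped, through the C7 methylene, to the C8 carbonyl, which is the α-protonated dienolate of an allenyl carbonyl compound.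
5. The dienoate comes from (S)-epichlorohydrin, isopropenylmagnesium bromide, propanoate dianion and a ketene Wittig reaction.

Key step: step 5

Assumption: (R)-α-ionone of high enantiomeric purity is treated as purchasable. Compounds 4–9 are 2RS mixtures, 11 is a mixture at the allene axis, and 15 and 27 are carbinol mixtures; each of these elements is erased later. TBS = tert-butyldimethylsilyl.

**Ring A half**

Step 1
Reactants: 1 (S)-epichlorohydrin
Product: 3 (2S)-2-(2-methylprop-2-en-1-yl)oxirane, via chlorohydrin 2 (not isolated)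
Conditions: CH2=C(CH3)MgBr (1.2 equiv), CuI (10 mol%), THF, −40 to −20 °C; then powdered NaOH, Et2O, rt
Reagents that add atoms: isopropenylmagnesium bromide, CC(=C)[Mg]Br
Why: Copper-catalysed Grignard opening of the epoxide at its unsubstituted carbon and Williamson-type closure of the chlorohydrin at the CH2Cl carbon both leave the stereocentre untouched, so the configuration of 1 is carried into 3.

Step 2
Reactants: 3 (2S)-2-(2-methylprop-2-en-1-yl)oxirane
Product: 5 (3RS,5R)-3-methyl-5-(2-methylprop-2-en-1-yl)oxolan-2-one, via hydroxy acid 4 (not isolated)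
Conditions: EtCO2H (1.5 equiv), LDA (3.1 equiv), THF, 0 °C, then 3, 45 °C; 1 M HCl; p-TsOH (cat.), CH2Cl2, rt
Reagents that add atoms: propanoic acid, CCC(=O)O
Why: Alkylation of the carboxylic acid dianion by SN2 opening of the terminal epoxide followed by acid-induced lactonisation should give the γ-lactone with the carbinol centre unchanged, the uncontrolled methyl-bearing centre being destroyed in step 4.

Step 3
Reactants: 5 (3RS,5R)-3-methyl-5-(2-methylprop-2-en-1-yl)oxolan-2-one
Product: 8 (2RS,4R)-4-[(tert-butyldimethylsilyl)oxy]-2,6-dimethylhept-6-enoic acid, via potassium hydroxy carboxylate 6 (not isolated), via silyl ester silyl ether 7 (not isolated)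
Conditions: KOH (1.05 equiv), MeOH/H2O, rt, evaporate; TBSCl (2.5 equiv), imidazole, DMF, rt; THF/H2O/AcOH 8:1:1, rt, short
Reagents that add atoms: potassium hydroxide, [K+].[OH-]; tert-butyldimethylsilyl chloride, CC(C)(C)[Si](C)(C)Cl
Why: Saponification, exhaustive silylation and selective hydrolysis of the labile silyl ester is the standard way to hold a γ-hydroxy acid as its silyl ether acid without relactonisation.

Step 4
Reactants: 8 (2RS,4R)-4-[(tert-butyldimethylsilyl)oxy]-2,6-dimethylhept-6-enoic acid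
Product: 11 ethyl (6S)-6-[(tert-butyldimethylsilyl)oxy]-4,8-dimethylnona-2,3,8-trienoate, via acid chloride 9 (not isolated), via ketene 10 (not isolated)
Conditions: Me2C=C(Cl)NMe2 (1.1 equiv), CH2Cl2, 0 °C, used at once; added to Ph3P=CHCO2Et (1.1 equiv), Et3N (1.3 equiv), CH2Cl2, 0 °C to rt
Reagents that add atoms: ethyl (triphenylphosphoranylidene)acetate, CCOC(=O)C=P(c1ccccc1)(c1ccccc1)c1ccccc1
Why: Neutral acid chloride formation spares the silyl ether, Et3N dehydrochlorinates the α-branched acid chloride to the methyl ketene, and the Wittig reaction of this ketene with the stabilised ylide (the classical allenoate synthesis) should outrun [2+2] addition to the remote alkene at 0 °C, erasing the α-methyl centre and giving the allene as an inconsequential axis mixture.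

Step 5
Reactants: 11 ethyl (6S)-6-[(tert-butyldimethylsilyl)oxy]-4,8-dimethylnona-2,3,8-trienoate
Product: 12 ethyl 2-[(4R)-4-[(tert-butyldimethylsilyl)oxy]-2,6,6-trimethylcyclohex-1-en-1-yl]acetate
Conditions: Fe(acac)3 (30 mol%), PhSiH3 (2.5 equiv), EtOH/HOCH2CH2OH 5:1, 0.02 M, 60 °C, Ar
Reagents that add atoms: none
Why: Proposed new method: the trivalent iron hydride formed from Fe(acac)3 and PhSiH3 should transfer a hydrogen atom to the CH2 terminus of the 1,1-disubstituted alkene (Markovnikov MHAT) to give the tertiary radical at the future gem-dimethyl carbon, which as a nucleophilic radical adds to the electrophilic central carbon of the 2,3-dienoate in the plane of the ester-conjugated π bond; the ester-stabilised radical is then reduced by divalent iron to the dienolate and protonated by ethanol at the α-carbon, the closest known reaction type being the Fe(acac)3/PhSiH3 reductive olefin coupling (HAT-initiated Giese addition to acrylates and enones with formation of quaternary carbons) combined with radical addition to the central carbon of allenoates. Ring A closes in a 6-endo mode onto the digonal central allene carbon (the tether sits on the methyl-bearing allene terminus, so the C5=C6 bond ends up inside the ring), the 5-exo alternative being disfavoured because it would join two fully substituted carbons and leave an unstabilised vinyl radical. No stereocentre is created: the silyloxy-bearing carbon is remote from all reacting atoms and the allene axis disappears. The step needs hydrogen-atom transfer to the isopropenyl group rather than to the allene or the product alkene, which the faster MHAT to unhindered 1,1-disubstituted alkenes and the high dilution should secure, and α- rather than γ-protonation of the dienolate, which kinetic protonation and the strain of an exocyclic conjugated alkene next to the gem-dimethyl group both favour.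

Step 6
Reactants: 12 ethyl 2-[(4R)-4-[(tert-butyldimethylsilyl)oxy]-2,6,6-trimethylcyclohex-1-en-1-yl]acetate
Product: 13 2-[(4R)-4-[(tert-butyldimethylsilyl)oxy]-2,6,6-trimethylcyclohex-1-en-1-yl]-N-methoxy-N-methylacetamide
Conditions: MeONHMe·HCl (3 equiv), i-PrMgCl (6 equiv), THF, −20 to 0 °C
Reagents that add atoms: N,O-dimethylhydroxylamine hydrochloride, CNOC.Cl
Why: Weinreb amidation of the ester by the preformed chloromagnesium amide should be faster than enolisation of the skipped ester at low temperature.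

Step 7
Reactants: 13 2-[(4R)-4-[(tert-butyldimethylsilyl)oxy]-2,6,6-trimethylcyclohex-1-en-1-yl]-N-methoxy-N-methylacetamide
Product: 14 1-[(4R)-4-[(tert-butyldimethylsilyl)oxy]-2,6,6-trimethylcyclohex-1-en-1-yl]but-3-en-2-one
Conditions: CH2=CHMgBr (1.5 equiv), THF, −10 °C; inverse quench into cold 1 M HCl
Reagents that add atoms: vinylmagnesium bromide, C=C[Mg]Br
Why: In this Weinreb ketone synthesis the chelated tetrahedral adduct prevents over-addition, and the inverse acidic quench prevents conjugate addition of the released amine to the vinyl ketone.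

Step 8
Reactants: 14 1-[(4R)-4-[(tert-butyldimethylsilyl)oxy]-2,6,6-trimethylcyclohex-1-en-1-yl]but-3-en-2-one
Product: 15 (4RS)-1-[(4R)-4-[(tert-butyldimethylsilyl)oxy]-2,6,6-trimethylcyclohex-1-en-1-yl]-4-hydroxy-5,5-dimethoxy-3-methylidenepentan-2-one
Conditions: (MeO)2CHCHO (60% aq., 2 equiv), DABCO (0.5 equiv), 1,4-dioxane/H2O, rt
Reagents that add atoms: 2,2-dimethoxyacetaldehyde, COC(OC)C=O
Why: The Morita–Baylis–Hillman reaction of an alkyl vinyl ketone with an activated α,α-dialkoxy aldehyde is fast under DABCO in aqueous dioxane, and the new carbinol centre need not be controlled because it becomes an sp2 carbon in step 9.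

Step 9
Reactants: 15 (4RS)-1-[(4R)-4-[(tert-butyldimethylsilyl)oxy]-2,6,6-trimethylcyclohex-1-en-1-yl]-4-hydroxy-5,5-dimethoxy-3-methylidenepentan-2-one
Product: 16 (3Z)-3-(bromomethyl)-1-[(4R)-4-[(tert-butyldimethylsilyl)oxy]-2,6,6-trimethylcyclohex-1-en-1-yl]-5,5-dimethoxypent-3-en-2-one
Conditions: NBS (1.3 equiv), Me2S (1.5 equiv), CH2Cl2, −20 to 0 °C
Reagents that add atoms: N-bromosuccinimide, O=C1CCC(=O)N1Br
Why: SN2' bromination of a Baylis–Hillman alcohol through its alkoxysulfonium salt should give the rearranged primary allylic bromide with the acyl group trans to the acetal-bearing carbon, which is the geometry the target needs at the 9,10-alkene.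

Step 10
Reactants: 16 (3Z)-3-(bromomethyl)-1-[(4R)-4-[(tert-butyldimethylsilyl)oxy]-2,6,6-trimethylcyclohex-1-en-1-yl]-5,5-dimethoxypent-3-en-2-one, 17 (2E)-dodec-2-enoic acid
Product: 19 (2E)-2-{[(4R)-4-[(tert-butyldimethylsilyl)oxy]-2,6,6-trimethylcyclohex-1-en-1-yl]acetyl}-4,4-dimethoxybut-2-en-1-yl (2E)-dodec-2-enoate, via potassium dodecenoate 18 (not isolated)
Conditions: 17 (1.2 equiv), KHCO3 (1.5 equiv), DMF, 0 °C to rt
Reagents that add atoms: none
Why: SN2 O-alkylation of the carboxylate by the very reactive 2-(bromomethyl)enone under weakly basic conditions keeps the alkene geometry, and any SN2' ester should funnel to this conjugated primary ester, which is the thermodynamic product.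

Step 11
Reactants: 19 (2E)-2-{[(4R)-4-[(tert-butyldimethylsilyl)oxy]-2,6,6-trimethylcyclohex-1-en-1-yl]acetyl}-4,4-dimethoxybut-2-en-1-yl (2E)-dodec-2-enoate
Product: 20 (2E)-2-{[(4R)-4-[(tert-butyldimethylsilyl)oxy]-2,6,6-trimethylcyclohex-1-en-1-yl]acetyl}-4-oxobut-2-en-1-yl (2E)-dodec-2-enoate
Conditions: Amberlyst-15, acetone/H2O 20:1, 0 °C to rt; used at once
Reagents that add atoms: water, O
Why: Acid-resin hydrolysis of the dimethyl acetal, as used for fumaraldehyde monoacetals, should free the aldehyde under conditions mild enough for the secondary silyl ether and the allylic ester.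

**Ring B half**

Step 12
Reactants: 21 (R)-α-ionone
Product: 22 2-methyl-2-{(E)-2-[(1R)-2,6,6-trimethylcyclohex-2-en-1-yl]ethenyl}-1,3-dioxolane
Conditions: TMSOCH2CH2OTMS (1.5 equiv), TMSOTf (2 mol%), CH2Cl2, −78 to −40 °C; pyridine quench
Reagents that add atoms: 1,2-bis(trimethylsilyloxy)ethane, C[Si](C)(C)OCCO[Si](C)(C)C
Why: TMSOTf-catalysed ketalisation with the bis-silyl ether of ethylene glycol at low temperature should protect the enone carbonyl without double-bond migration or epimerisation of the doubly allylic ring carbon.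

Step 13
Reactants: 22 2-methyl-2-{(E)-2-[(1R)-2,6,6-trimethylcyclohex-2-en-1-yl]ethenyl}-1,3-dioxolane
Product: 23 (4R)-3,5,5-trimethyl-4-[(E)-2-(2-methyl-1,3-dioxolan-2-yl)ethenyl]cyclohex-2-en-1-one
Conditions: t-BuOOH (70% aq., 5 equiv), Rh2(cap)4 (1 mol%; cap = caprolactamate), K2CO3 (cat.), CH2Cl2, rt
Reagents that add atoms: tert-butyl hydroperoxide, CC(C)(C)OO
Why: Radical allylic C–H oxidation with tert-butyl hydroperoxide should attack the ring methylene next to the trisubstituted alkene and spare the hindered doubly allylic methine, as in the known conversion of α-ionone into 3-oxo-α-ionone.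

Step 14
Reactants: 23 (4R)-3,5,5-trimethyl-4-[(E)-2-(2-methyl-1,3-dioxolan-2-yl)ethenyl]cyclohex-2-en-1-one
Product: 24 (1R,4R)-3,5,5-trimethyl-4-[(E)-2-(2-methyl-1,3-dioxolan-2-yl)ethenyl]cyclohex-2-en-1-ol
Conditions: LiBH(s-Bu)3 (L-Selectride, 1.2 equiv), THF, −78 °C; H2O quench
Reagents that add atoms: none
Why: 1,2-Reduction of the β,β-disubstituted cyclohexenone by the bulky hydride should occur from the face opposite the axial methyl of the gem-dimethyl group (the side chain being pseudoaxial to avoid allylic strain), which places the hydroxyl trans to the side chain and sets the (1R) centre under substrate control.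

Step 15
Reactants: 24 (1R,4R)-3,5,5-trimethyl-4-[(E)-2-(2-methyl-1,3-dioxolan-2-yl)ethenyl]cyclohex-2-en-1-ol
Product: 25 tert-butyldimethyl{[(1R,4R)-3,5,5-trimethyl-4-[(E)-2-(2-methyl-1,3-dioxolan-2-yl)ethenyl]cyclohex-2-en-1-yl]oxy}silane
Conditions: TBSCl (1.3 equiv), imidazole (2.5 equiv), DMF, rt
Reagents that add atoms: tert-butyldimethylsilyl chloride, CC(C)(C)[Si](C)(C)Cl
Why: Standard imidazole-promoted silylation of the secondary allylic alcohol.

Step 16
Reactants: 25 tert-butyldimethyl{[(1R,4R)-3,5,5-trimethyl-4-[(E)-2-(2-methyl-1,3-dioxolan-2-yl)ethenyl]cyclohex-2-en-1-yl]oxy}silane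
Product: 26 (3E)-4-[(1R,4R)-4-[(tert-butyldimethylsilyl)oxy]-2,6,6-trimethylcyclohex-2-en-1-yl]but-3-en-2-one
Conditions: PPTS (10 mol%), acetone/H2O 10:1, rt
Reagents that add atoms: water, O
Why: Mild acid-catalysed hydrolysis of the allylic dioxolane should regenerate the enone while the secondary silyl ether survives.

Step 17
Reactants: 26 (3E)-4-[(1R,4R)-4-[(tert-butyldimethylsilyl)oxy]-2,6,6-trimethylcyclohex-2-en-1-yl]but-3-en-2-one
Product: 27 (1E,3RS)-1-[(1R,4R)-4-[(tert-butyldimethylsilyl)oxy]-2,6,6-trimethylcyclohex-2-en-1-yl]-3-methylpenta-1,4-dien-3-ol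
Conditions: CH2=CHMgBr (1.5 equiv), THF, −20 to 0 °C; aq. NH4Cl
Reagents that add atoms: vinylmagnesium bromide, C=C[Mg]Br
Why: 1,2-Grignard addition of vinylmagnesium bromide to the enone follows the classical vinyl-ionol synthesis, and the new tertiary carbinol centre is irrelevant because it is ionised in step 18.

Step 18
Reactants: 27 (1E,3RS)-1-[(1R,4R)-4-[(tert-butyldimethylsilyl)oxy]-2,6,6-trimethylcyclohex-2-en-1-yl]-3-methylpenta-1,4-dien-3-ol
Product: 28 [(2E,4E)-5-[(1R,4R)-4-[(tert-butyldimethylsilyl)oxy]-2,6,6-trimethylcyclohex-2-en-1-yl]-3-methylpenta-2,4-dien-1-yl]triphenylphosphonium bromide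
Conditions: PPh3·HBr (1.05 equiv), CH2Cl2, 0 °C to rt; crystallise
Reagents that add atoms: triphenylphosphine hydrobromide, Br.c1ccc(cc1)P(c1ccccc1)c1ccccc1
Why: Ionisation of the doubly allylic tertiary alcohol and capture of the pentadienyl cation by PPh3 at its unhindered terminus (allylic transposition) is the standard route to C15 Wittig salts and should give mainly the 2E isomer, purified by crystallisation.

Step 19
Reactants: 28 [(2E,4E)-5-[(1R,4R)-4-[(tert-butyldimethylsilyl)oxy]-2,6,6-trimethylcyclohex-2-en-1-yl]-3-methylpenta-2,4-dien-1-yl]triphenylphosphonium bromide, 29 (2E,4E,6E)-2,7-dimethylocta-2,4,6-trienedial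
Product: 31 (2E,4E,6E,8E,10E,12E)-13-[(1R,4R)-4-[(tert-butyldimethylsilyl)oxy]-2,6,6-trimethylcyclohex-2-en-1-yl]-2,7,11-trimethyltrideca-2,4,6,8,10,12-hexaenal, via ylide 30 (not isolated)
Conditions: 29 (2.5 equiv), NaOMe (1.05 equiv), CH2Cl2/MeOH, −10 °C to rt; then heptane, 80 °C, dark (E/Z equilibration)
Reagents that add atoms: none
Why: Wittig olefination of the excess dialdehyde should stop after one formyl group because the second is deactivated once the polyene is lengthened, and thermal equilibration should convert the new disubstituted alkene to the all-E form.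

Step 20
Reactants: 31 (2E,4E,6E,8E,10E,12E)-13-[(1R,4R)-4-[(tert-butyldimethylsilyl)oxy]-2,6,6-trimethylcyclohex-2-en-1-yl]-2,7,11-trimethyltrideca-2,4,6,8,10,12-hexaenal
Product: 32 (2E,4E,6E,8E,10E,12E)-13-[(1R,4R)-4-[(tert-butyldimethylsilyl)oxy]-2,6,6-trimethylcyclohex-2-en-1-yl]-2,7,11-trimethyltrideca-2,4,6,8,10,12-hexaen-1-ol
Conditions: NaBH4 (1.0 equiv), THF/EtOH, 0 °C
Reagents that add atoms: none
Why: Chemoselective 1,2-reduction of the polyenal by borohydride.

Step 21
Reactants: 32 (2E,4E,6E,8E,10E,12E)-13-[(1R,4R)-4-[(tert-butyldimethylsilyl)oxy]-2,6,6-trimethylcyclohex-2-en-1-yl]-2,7,11-trimethyltrideca-2,4,6,8,10,12-hexaen-1-ol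
Product: 33 [(2E,4E,6E,8E,10E,12E)-13-[(1R,4R)-4-[(tert-butyldimethylsilyl)oxy]-2,6,6-trimethylcyclohex-2-en-1-yl]-2,7,11-trimethyltrideca-2,4,6,8,10,12-hexaen-1-yl]triphenylphosphonium bromide
Conditions: PPh3·HBr (1.05 equiv), CH2Cl2, 0 °C, dark
Reagents that add atoms: triphenylphosphine hydrobromide, Br.c1ccc(cc1)P(c1ccccc1)c1ccccc1
Why: Acid-mediated formation of the polyenyl cation and capture by PPh3 at the chain terminus, the standard entry to apo-carotenyl Wittig salts, should give the fully conjugated C25 salt.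

**Union and completion**

Step 22
Reactants: 33 [(2E,4E,6E,8E,10E,12E)-13-[(1R,4R)-4-[(tert-butyldimethylsilyl)oxy]-2,6,6-trimethylcyclohex-2-en-1-yl]-2,7,11-trimethyltrideca-2,4,6,8,10,12-hexaen-1-yl]triphenylphosphonium bromide, 20 (2E)-2-{[(4R)-4-[(tert-butyldimethylsilyl)oxy]-2,6,6-trimethylcyclohex-1-en-1-yl]acetyl}-4-oxobut-2-en-1-yl (2E)-dodec-2-enoate
Product: 35 (3R,3'R,6'R)-3,3'-bis[(tert-butyldimethylsilyl)oxy]-8-oxo-7,8-dihydro-β,ε-caroten-19-yl (2E)-dodec-2-enoate, via ylide 34 (not isolated)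
Conditions: 1,2-epoxybutane (excess), CH2Cl2, 45 °C, dark, Ar; then EtOAc, 60 °C (E/Z equilibration)
Reagents that add atoms: none
Why: Wittig olefination under neutral epoxide conditions (bromide opens the epoxide and the resulting alkoxide deprotonates the salt) should take place at the aldehyde, the most electrophilic carbonyl, without exposing the acyloxymethyl enone to free base, and the new 11,12-alkene is equilibrated to E.

Step 23
Reactants: 35 (3R,3'R,6'R)-3,3'-bis[(tert-butyldimethylsilyl)oxy]-8-oxo-7,8-dihydro-β,ε-caroten-19-yl (2E)-dodec-2-enoate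
Product: 36 (3R,3'R,6'R)-3,3'-dihydroxy-8-oxo-7,8-dihydro-β,ε-caroten-19-yl (2E)-dodec-2-enoate (target)
Conditions: HF·pyridine (excess), pyridine, THF, 0 °C to rt, dark
Reagents that add atoms: none
Why: Fluoride-mediated cleavage of both secondary silyl ethers under buffered, weakly acidic conditions should spare the allylic ester, the skipped enone and the acid-sensitive allylic alcohol of ring B.

**Compound list**

1 | (S)-epichlorohydrin [(2S)-2-(chloromethyl)oxirane] | ClC[C@@H]1CO1 | starting material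
2 | (2S)-1-chloro-4-methylpent-4-en-2-ol | ClC[C@@H](O)CC(C)=C | intermediate
3 | (2S)-2-(2-methylprop-2-en-1-yl)oxirane | C1[C@@H](O1)CC(C)=C | intermediate
4 | (2RS,4R)-4-hydroxy-2,6-dimethylhept-6-enoic acid | OC(=O)C(C)C[C@@H](O)CC(C)=C | intermediate
5 | (3RS,5R)-3-methyl-5-(2-methylprop-2-en-1-yl)oxolan-2-one | CC1C[C@@H](OC1=O)CC(C)=C | intermediate
6 | potassium (2RS,4R)-4-hydroxy-2,6-dimethylhept-6-enoate | [K+].[O-]C(=O)C(C)C[C@@H](O)CC(C)=C | intermediate
7 | tert-butyldimethylsilyl (2RS,4R)-4-[(tert-butyldimethylsilyl)oxy]-2,6-dimethylhept-6-enoate | CC(C)(C)[Si](C)(C)OC(=O)C(C)C[C@@H](O[Si](C)(C)C(C)(C)C)CC(C)=C | intermediate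
8 | (2RS,4R)-4-[(tert-butyldimethylsilyl)oxy]-2,6-dimethylhept-6-enoic acid | OC(=O)C(C)C[C@@H](O[Si](C)(C)C(C)(C)C)CC(C)=C | intermediate
9 | (2RS,4R)-4-[(tert-butyldimethylsilyl)oxy]-2,6-dimethylhept-6-enoyl chloride | ClC(=O)C(C)C[C@@H](O[Si](C)(C)C(C)(C)C)CC(C)=C | intermediate
10 | (4S)-4-[(tert-butyldimethylsilyl)oxy]-2,6-dimethylhepta-1,6-dien-1-one (ketene) | O=C=C(C)C[C@@H](O[Si](C)(C)C(C)(C)C)CC(C)=C | intermediate
11 | ethyl (6S)-6-[(tert-butyldimethylsilyl)oxy]-4,8-dimethylnona-2,3,8-trienoate | CCOC(=O)C=C=C(C)C[C@@H](O[Si](C)(C)C(C)(C)C)CC(C)=C | intermediate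
12 | ethyl 2-[(4R)-4-[(tert-butyldimethylsilyl)oxy]-2,6,6-trimethylcyclohex-1-en-1-yl]acetate | CCOC(=O)CC1=C(C)C[C@@H](O[Si](C)(C)C(C)(C)C)CC1(C)C | intermediate
13 | 2-[(4R)-4-[(tert-butyldimethylsilyl)oxy]-2,6,6-trimethylcyclohex-1-en-1-yl]-N-methoxy-N-methylacetamide | CON(C)C(=O)CC1=C(C)C[C@@H](O[Si](C)(C)C(C)(C)C)CC1(C)C | intermediate
14 | 1-[(4R)-4-[(tert-butyldimethylsilyl)oxy]-2,6,6-trimethylcyclohex-1-en-1-yl]but-3-en-2-one | C=CC(=O)CC1=C(C)C[C@@H](O[Si](C)(C)C(C)(C)C)CC1(C)C | intermediate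
15 | (4RS)-1-[(4R)-4-[(tert-butyldimethylsilyl)oxy]-2,6,6-trimethylcyclohex-1-en-1-yl]-4-hydroxy-5,5-dimethoxy-3-methylidenepentan-2-one | COC(OC)C(O)C(=C)C(=O)CC1=C(C)C[C@@H](O[Si](C)(C)C(C)(C)C)CC1(C)C | intermediate
16 | (3Z)-3-(bromomethyl)-1-[(4R)-4-[(tert-butyldimethylsilyl)oxy]-2,6,6-trimethylcyclohex-1-en-1-yl]-5,5-dimethoxypent-3-en-2-one | BrC\C(=C/C(OC)OC)C(=O)CC1=C(C)C[C@@H](O[Si](C)(C)C(C)(C)C)CC1(C)C | intermediate
17 | (2E)-dodec-2-enoic acid | CCCCCCCCC/C=C/C(=O)O | starting material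
18 | potassium (2E)-dodec-2-enoate | CCCCCCCCC/C=C/C(=O)[O-].[K+] | intermediate
19 | (2E)-2-{[(4R)-4-[(tert-butyldimethylsilyl)oxy]-2,6,6-trimethylcyclohex-1-en-1-yl]acetyl}-4,4-dimethoxybut-2-en-1-yl (2E)-dodec-2-enoate | CCCCCCCCC/C=C/C(=O)OC\C(=C/C(OC)OC)C(=O)CC1=C(C)C[C@@H](O[Si](C)(C)C(C)(C)C)CC1(C)C | intermediate
20 | (2E)-2-{[(4R)-4-[(tert-butyldimethylsilyl)oxy]-2,6,6-trimethylcyclohex-1-en-1-yl]acetyl}-4-oxobut-2-en-1-yl (2E)-dodec-2-enoate | CCCCCCCCC/C=C/C(=O)OC\C(=C/C=O)C(=O)CC1=C(C)C[C@@H](O[Si](C)(C)C(C)(C)C)CC1(C)C | intermediate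
21 | (R)-α-ionone [(3E)-4-[(1R)-2,6,6-trimethylcyclohex-2-en-1-yl]but-3-en-2-one] | CC(=O)/C=C/[C@H]1C(C)=CCCC1(C)C | starting material
22 | 2-methyl-2-{(E)-2-[(1R)-2,6,6-trimethylcyclohex-2-en-1-yl]ethenyl}-1,3-dioxolane | CC1(OCCO1)/C=C/[C@H]1C(C)=CCCC1(C)C | intermediate
23 | (4R)-3,5,5-trimethyl-4-[(E)-2-(2-methyl-1,3-dioxolan-2-yl)ethenyl]cyclohex-2-en-1-one | CC1(OCCO1)/C=C/[C@H]1C(C)=CC(=O)CC1(C)C | intermediate
24 | (1R,4R)-3,5,5-trimethyl-4-[(E)-2-(2-methyl-1,3-dioxolan-2-yl)ethenyl]cyclohex-2-en-1-ol | CC1(OCCO1)/C=C/[C@H]1C(C)=C[C@H](O)CC1(C)C | intermediate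
25 | tert-butyldimethyl{[(1R,4R)-3,5,5-trimethyl-4-[(E)-2-(2-methyl-1,3-dioxolan-2-yl)ethenyl]cyclohex-2-en-1-yl]oxy}silane | CC1(OCCO1)/C=C/[C@H]1C(C)=C[C@H](O[Si](C)(C)C(C)(C)C)CC1(C)C | intermediate
26 | (3E)-4-[(1R,4R)-4-[(tert-butyldimethylsilyl)oxy]-2,6,6-trimethylcyclohex-2-en-1-yl]but-3-en-2-one | CC(=O)/C=C/[C@H]1C(C)=C[C@H](O[Si](C)(C)C(C)(C)C)CC1(C)C | intermediate
27 | (1E,3RS)-1-[(1R,4R)-4-[(tert-butyldimethylsilyl)oxy]-2,6,6-trimethylcyclohex-2-en-1-yl]-3-methylpenta-1,4-dien-3-ol | C=CC(C)(O)/C=C/[C@H]1C(C)=C[C@H](O[Si](C)(C)C(C)(C)C)CC1(C)C | intermediate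
28 | [(2E,4E)-5-[(1R,4R)-4-[(tert-butyldimethylsilyl)oxy]-2,6,6-trimethylcyclohex-2-en-1-yl]-3-methylpenta-2,4-dien-1-yl]triphenylphosphonium bromide | [Br-].c1ccc(cc1)[P+](c1ccccc1)(c1ccccc1)C/C=C(C)/C=C/[C@H]1C(C)=C[C@H](O[Si](C)(C)C(C)(C)C)CC1(C)C | intermediate
29 | (2E,4E,6E)-2,7-dimethylocta-2,4,6-trienedial | O=C/C(C)=C/C=C/C=C(C)/C=O | starting material
30 | ylide of 28 [(2E,4E)-5-[(1R,4R)-4-[(tert-butyldimethylsilyl)oxy]-2,6,6-trimethylcyclohex-2-en-1-yl]-3-methylpenta-2,4-dien-1-ylidene]triphenylphosphorane | C(/C=C(C)/C=C/[C@H]1C(C)=C[C@H](O[Si](C)(C)C(C)(C)C)CC1(C)C)=P(c1ccccc1)(c1ccccc1)c1ccccc1 | intermediate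
31 | (2E,4E,6E,8E,10E,12E)-13-[(1R,4R)-4-[(tert-butyldimethylsilyl)oxy]-2,6,6-trimethylcyclohex-2-en-1-yl]-2,7,11-trimethyltrideca-2,4,6,8,10,12-hexaenal | O=C/C(C)=C/C=C/C=C(C)/C=C/C=C(C)/C=C/[C@H]1C(C)=C[C@H](O[Si](C)(C)C(C)(C)C)CC1(C)C | intermediate
32 | (2E,4E,6E,8E,10E,12E)-13-[(1R,4R)-4-[(tert-butyldimethylsilyl)oxy]-2,6,6-trimethylcyclohex-2-en-1-yl]-2,7,11-trimethyltrideca-2,4,6,8,10,12-hexaen-1-ol | OC/C(C)=C/C=C/C=C(C)/C=C/C=C(C)/C=C/[C@H]1C(C)=C[C@H](O[Si](C)(C)C(C)(C)C)CC1(C)C | intermediate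
33 | [(2E,4E,6E,8E,10E,12E)-13-[(1R,4R)-4-[(tert-butyldimethylsilyl)oxy]-2,6,6-trimethylcyclohex-2-en-1-yl]-2,7,11-trimethyltrideca-2,4,6,8,10,12-hexaen-1-yl]triphenylphosphonium bromide | [Br-].c1ccc(cc1)[P+](c1ccccc1)(c1ccccc1)C/C(C)=C/C=C/C=C(C)/C=C/C=C(C)/C=C/[C@H]1C(C)=C[C@H](O[Si](C)(C)C(C)(C)C)CC1(C)C | intermediate
34 | ylide of 33 [(2E,4E,6E,8E,10E,12E)-13-[(1R,4R)-4-[(tert-butyldimethylsilyl)oxy]-2,6,6-trimethylcyclohex-2-en-1-yl]-2,7,11-trimethyltrideca-2,4,6,8,10,12-hexaen-1-ylidene]triphenylphosphorane | C(/C(C)=C/C=C/C=C(C)/C=C/C=C(C)/C=C/[C@H]1C(C)=C[C@H](O[Si](C)(C)C(C)(C)C)CC1(C)C)=P(c1ccccc1)(c1ccccc1)c1ccccc1 | intermediate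
35 | (3R,3'R,6'R)-3,3'-bis[(tert-butyldimethylsilyl)oxy]-8-oxo-7,8-dihydro-β,ε-caroten-19-yl (2E)-dodec-2-enoate | CCCCCCCCC/C=C/C(=O)OC\C(=C/C=C/C(C)=C/C=C/C=C(C)/C=C/C=C(C)/C=C/[C@H]1C(C)=C[C@H](O[Si](C)(C)C(C)(C)C)CC1(C)C)C(=O)CC1=C(C)C[C@@H](O[Si](C)(C)C(C)(C)C)CC1(C)C | intermediate
36 | (3R,3'R,6'R)-3,3'-dihydroxy-8-oxo-7,8-dihydro-β,ε-caroten-19-yl (2E)-dodec-2-enoate (siphonein) | CCCCCCCCC/C=C/C(=O)OC\C(=C/C=C/C(C)=C/C=C/C=C(C)/C=C/C=C(C)/C=C/[C@H]1C(C)=C[C@H](O)CC1(C)C)C(=O)CC1=C(C)C[C@@H](O)CC1(C)C | target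

**Step count and risks**

Total steps: 23. Longest linear sequence: 13 steps (steps 1–11, 22 and 23, from 1).

Most likely to fail:

1. Step 5 (proposed new method). What may go wrong: hydrogen-atom transfer to the alkyl-substituted allene bond instead of the isopropenyl group, intermolecular radical addition to a second allenoate, or γ-protonation of the dienolate leading to the conjugated exocyclic isomer. Fallback with known chemistry that forms the same ring bond: it sets out from acid chloride 9 (generated from 8 as in step 4). Claisen-type C-acylation of the lithium enolate of ethyl acetate (LDA, EtOAc, THF, −78 °C) should give the β-keto ester ethyl (4RS,6R)-6-[(tert-butyldimethylsilyl)oxy]-4,8-dimethyl-3-oxonon-8-enoate F1. The known HAT-initiated alkene–ketone radical cyclisation (Fe(acac)3, PhSiH3, EtOH, 60 °C), in which the same tertiary radical adds to the ketone carbon, should then give the tertiary alcohol ethyl 2-[(4R)-4-[(tert-butyldimethylsilyl)oxy]-1-hydroxy-2,6,6-trimethylcyclohexyl]acetate F2. Dehydration (SOCl2, pyridine, 0 °C) should give 12 together with the conjugated alkylidene ester ethyl 2-[(4R)-4-[(tert-butyldimethylsilyl)oxy]-2,6,6-trimethylcyclohexylidene]acetate F3, which is converted into 12 by kinetic deconjugation (LDA, THF/DMPU, −78 °C; AcOH quench). The fallback comes back to the route at 12.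

2. Step 8. What may go wrong: amine-induced dimerisation or polymerisation of the vinyl ketone, base-induced loss of the skipped alkene position, or slow addition to the hydrated aldehyde. Fallback by a stoichiometric conjugate addition–aldol–elimination sequence: it sets out from 14. Conjugate addition of Me2AlSePh (CH2Cl2, −78 °C) should give the aluminium enolate, which is trapped with anhydrous 2,2-dimethoxyacetaldehyde to give the β-seleno aldol (3RS,4RS)-1-[(4R)-4-[(tert-butyldimethylsilyl)oxy]-2,6,6-trimethylcyclohex-1-en-1-yl]-4-hydroxy-5,5-dimethoxy-3-[(phenylselanyl)methyl]pentan-2-one F4. Oxidation (H2O2, pyridine, CH2Cl2, 0 °C) and selenoxide syn-elimination toward the only β-hydrogen should give 15, where the fallback comes back to the route.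

3. Step 22. What may go wrong: SN2' displacement of the allylic carboxylate or conjugate addition by the ylide at the doubly activated alkene, and enolisation at the methylene between ring A and the ketone. Fallback that installs the ester last: it sets out from 16.
   - Sodium formate (DMF, rt) should give the formate (2E)-2-{[(4R)-4-[(tert-butyldimethylsilyl)oxy]-2,6,6-trimethylcyclohex-1-en-1-yl]acetyl}-4,4-dimethoxybut-2-en-1-yl formate F5.
   - Mild methanolysis (KHCO3, MeOH, 0 °C) should give the alcohol (3E)-1-[(4R)-4-[(tert-butyldimethylsilyl)oxy]-2,6,6-trimethylcyclohex-1-en-1-yl]-3-(hydroxymethyl)-5,5-dimethoxypent-3-en-2-one F6.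
   - Silylation (TBSCl, imidazole) should give the silyl ether (3E)-3-({[tert-butyl(dimethyl)silyl]oxy}methyl)-1-[(4R)-4-[(tert-butyldimethylsilyl)oxy]-2,6,6-trimethylcyclohex-1-en-1-yl]-5,5-dimethoxypent-3-en-2-one F7, whose silyloxy group is a poor leaving group.
   - Acetal hydrolysis (Amberlyst-15, wet acetone) should give the aldehyde (2E)-3-({[tert-butyl(dimethyl)silyl]oxy}methyl)-5-[(4R)-4-[(tert-butyldimethylsilyl)oxy]-2,6,6-trimethylcyclohex-1-en-1-yl]-4-oxopent-2-enal F8.
   - Wittig reaction with ylide 34 (from 33, 1,2-epoxybutane) should give 3,19,3'-tris-O-(tert-butyldimethylsilyl)siphonaxanthin F9.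
   - HF·pyridine should give siphonaxanthin [(3R,3'R,6'R)-3,19,3'-trihydroxy-7,8-dihydro-β,ε-caroten-8-one] F10.
   - Chemoselective acylation of the primary allylic hydroxyl with 17 (EDC·HCl, DMAP cat., CH2Cl2, −20 °C) brings the fallback back to the route at 36.

**Further compounds**

F1 | step 5 | ethyl (4RS,6R)-6-[(tert-butyldimethylsilyl)oxy]-4,8-dimethyl-3-oxonon-8-enoate | CCOC(=O)CC(=O)C(C)C[C@@H](O[Si](C)(C)C(C)(C)C)CC(C)=C
F2 | step 5 | ethyl 2-[(4R)-4-[(tert-butyldimethylsilyl)oxy]-1-hydroxy-2,6,6-trimethylcyclohexyl]acetate | CCOC(=O)CC1(O)C(C)C[C@@H](O[Si](C)(C)C(C)(C)C)CC1(C)C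
F3 | step 5 | ethyl 2-[(4R)-4-[(tert-butyldimethylsilyl)oxy]-2,6,6-trimethylcyclohexylidene]acetate | CCOC(=O)C=C1C(C)C[C@@H](O[Si](C)(C)C(C)(C)C)CC1(C)C
F4 | step 8 | (3RS,4RS)-1-[(4R)-4-[(tert-butyldimethylsilyl)oxy]-2,6,6-trimethylcyclohex-1-en-1-yl]-4-hydroxy-5,5-dimethoxy-3-[(phenylselanyl)methyl]pentan-2-one | COC(OC)C(O)C(C[Se]c1ccccc1)C(=O)CC1=C(C)C[C@@H](O[Si](C)(C)C(C)(C)C)CC1(C)C
F5 | step 22 | (2E)-2-{[(4R)-4-[(tert-butyldimethylsilyl)oxy]-2,6,6-trimethylcyclohex-1-en-1-yl]acetyl}-4,4-dimethoxybut-2-en-1-yl formate | O=COC\C(=C/C(OC)OC)C(=O)CC1=C(C)C[C@@H](O[Si](C)(C)C(C)(C)C)CC1(C)C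
F6 | step 22 | (3E)-1-[(4R)-4-[(tert-butyldimethylsilyl)oxy]-2,6,6-trimethylcyclohex-1-en-1-yl]-3-(hydroxymethyl)-5,5-dimethoxypent-3-en-2-one | OC\C(=C/C(OC)OC)C(=O)CC1=C(C)C[C@@H](O[Si](C)(C)C(C)(C)C)CC1(C)C
F7 | step 22 | (3E)-3-({[tert-butyl(dimethyl)silyl]oxy}methyl)-1-[(4R)-4-[(tert-butyldimethylsilyl)oxy]-2,6,6-trimethylcyclohex-1-en-1-yl]-5,5-dimethoxypent-3-en-2-one | CC(C)(C)[Si](C)(C)OC\C(=C/C(OC)OC)C(=O)CC1=C(C)C[C@@H](O[Si](C)(C)C(C)(C)C)CC1(C)C
F8 | step 22 | (2E)-3-({[tert-butyl(dimethyl)silyl]oxy}methyl)-5-[(4R)-4-[(tert-butyldimethylsilyl)oxy]-2,6,6-trimethylcyclohex-1-en-1-yl]-4-oxopent-2-enal | CC(C)(C)[Si](C)(C)OC\C(=C/C=O)C(=O)CC1=C(C)C[C@@H](O[Si](C)(C)C(C)(C)C)CC1(C)C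
F9 | step 22 | 3,19,3'-tris-O-(tert-butyldimethylsilyl)siphonaxanthin | CC(C)(C)[Si](C)(C)OC\C(=C/C=C/C(C)=C/C=C/C=C(C)/C=C/C=C(C)/C=C/[C@H]1C(C)=C[C@H](O[Si](C)(C)C(C)(C)C)CC1(C)C)C(=O)CC1=C(C)C[C@@H](O[Si](C)(C)C(C)(C)C)CC1(C)C
F10 | step 22 | siphonaxanthin [(3R,3'R,6'R)-3,19,3'-trihydroxy-7,8-dihydro-β,ε-caroten-8-one] | OC\C(=C/C=C/C(C)=C/C=C/C=C(C)/C=C/C=C(C)/C=C/[C@H]1C(C)=C[C@H](O)CC1(C)C)C(=O)CC1=C(C)C[C@@H](O)CC1(C)C
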